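**Plan**

1. The target is two identical 2-hydroxy-5-methoxy-6-methyl-1,4-benzoquinone rings joined C3 to C3 by a (CH2)14 chain (C1'–C14'). It has no stereocentre and no stereogenic double bond, so no stereochemistry has to be set.
2. Retrosynthetic cuts, in order: (a) each quinone back to a 2-alkyl-4,6-dimethoxy-5-methylresorcinol, with the hydroxyls flanking the chain and the methoxyls flanking the methyl, carried as its bis(MOM) ether; (b) the tether at C4'–C5' and C10'–C11', giving two arylbutyl bromides and a six-carbon di-Grignard reagent; (c) the aryl–C1' bond, giving an aryllithium and 1,4-dibromobutane.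
3. Enabling feature: the fourteen chain carbons between the two six-membered rings carry only hydrogen. C4'–C5' and C10'–C11' are therefore plain CH2–CH2 bonds that a 4 + 6 + 4 alkyl–alkyl coupling can make with nothing to reduce or remove afterwards, and the hexasubstituted arene holds only ethers and acetals.
4. Forward: 2,6-dimethoxytoluene is taken through the dibromide, bis-boronate, resorcinol and bis(MOM) ether, then ortho-lithiated and alkylated to the bromobutyl arene. Two of these are spliced onto hexane-1,6-diylbis(magnesium bromide) in one copper-catalysed operation. MOM removal and oxidative demethylation then reveal both hydroxyquinones. No ring is built; both carbocycles come from the starting arene.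

Key step: step 7

**Route**

Step 1
Reactants: 1 2,6-dimethoxytoluene
Product: 2 1,5-dibromo-2,4-dimethoxy-3-methylbenzene
Conditions: NBS (2.2 equiv), MeCN, rt to 50 °C, dark
Reagents that add atoms: N-bromosuccinimide, O=C1CCC(=O)N1Br
Why: Electrophilic aromatic bromination, in which the two ring positions that are ortho to one methoxy group and para to the other are the only activated sites, while polar, initiator-free conditions leave the benzylic methyl untouched.

Step 2
Reactants: 2 1,5-dibromo-2,4-dimethoxy-3-methylbenzene
Product: 3 2,2'-(4,6-dimethoxy-5-methyl-1,3-phenylene)bis(4,4,5,5-tetramethyl-1,3,2-dioxaborolane)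
Conditions: B2pin2 (2.6 equiv), PdCl2(dppf) (5 mol %), KOAc (6 equiv), 1,4-dioxane, 90 °C
Reagents that add atoms: bis(pinacolato)diboron, CC1(C)OB(OC1(C)C)B1OC(C)(C)C(C)(C)O1
Why: Miyaura borylation, in which oxidative addition of each C–Br bond to zerovalent palladium, acetate-assisted transmetalation with the diboron reagent and reductive elimination convert both bromides, each with only one ortho substituent, into pinacol boronates.

Step 3
Reactants: 3 2,2'-(4,6-dimethoxy-5-methyl-1,3-phenylene)bis(4,4,5,5-tetramethyl-1,3,2-dioxaborolane)
Product: 4 4,6-dimethoxy-5-methylbenzene-1,3-diol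
Conditions: 30% aq H2O2, NaOH, THF–H2O, 0 °C, under N2
Reagents that add atoms: hydrogen peroxide, OO
Why: Oxidation of an arylboronate by hydroperoxide through a boron ate complex and 1,2-aryl shift from boron to oxygen places a hydroxyl exactly where each boron stood, and cold oxygen-free conditions should protect the electron-rich resorcinol.

Step 4
Reactants: 4 4,6-dimethoxy-5-methylbenzene-1,3-diol
Product: 5 1,5-bis(methoxymethoxy)-2,4-dimethoxy-3-methylbenzene
Conditions: NaH (2.5 equiv), MOMCl (2.4 equiv), DMF, 0 °C to rt
Reagents that add atoms: chloromethyl methyl ether, COCCl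
Why: Williamson-type O-alkylation of the bis-phenoxide by the hard electrophile MOMCl gives the bis-acetal, which serves both as base-stable protection and as the directing group for the next step.

Step 5
Reactants: 5 1,5-bis(methoxymethoxy)-2,4-dimethoxy-3-methylbenzene; 6 1,4-dibromobutane
Product: 8 2-(4-bromobutyl)-1,3-bis(methoxymethoxy)-4,6-dimethoxy-5-methylbenzene, via [2,6-bis(methoxymethoxy)-3,5-dimethoxy-4-methylphenyl]lithium 7 (not isolated)
Conditions: n-BuLi (1.1 equiv), THF, 0 °C, 1 h; then cannulated into 6 (5 equiv), THF, −78 °C to rt
Reagents that add atoms: none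
Why: Directed ortho-metalation removes the only ring hydrogen, which sits between two chelating OMOM groups, and the aryllithium then displaces one bromide of the dibromide by SN2, inverse addition into a fivefold excess keeping the second C–Br bond intact.

Step 6
Reactants: 9 1,6-dibromohexane
Product: 10 hexane-1,6-diylbis(magnesium bromide) (titrated THF solution)
Conditions: Mg turnings (4 equiv, activated with a crystal of I2), THF, 35–45 °C, slow addition of 9 at high dilution
Reagents that add atoms: magnesium, [Mg]
Why: Grignard formation by insertion of magnesium into both primary C–Br bonds, where the six-carbon spacer rules out 1,2- or 1,3-elimination and slow, dilute addition should limit Wurtz coupling.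

Step 7
Reactants: 8 2-(4-bromobutyl)-1,3-bis(methoxymethoxy)-4,6-dimethoxy-5-methylbenzene (2.3 equiv); 10 hexane-1,6-diylbis(magnesium bromide) (1 equiv)
Product: 11 1,14-bis[2,6-bis(methoxymethoxy)-3,5-dimethoxy-4-methylphenyl]tetradecane
Conditions: Li2CuCl4 (6 mol %), NMP (8 equiv), THF, 0 to 20 °C, 10 added by syringe pump over 3 h
Reagents that add atoms: none
Why: Li2CuCl4, a divalent copper salt, is reduced by the first drops of 10 to a monovalent copper alkylcuprate; this attacks the primary C–Br carbon of 8 in an SN2-like oxidative addition to a trivalent copper dialkyl, and reductive elimination forges C4'–C5' at one terminus and C10'–C11' at the other while returning monovalent copper. NMP keeps the cuprate soluble and long-lived, so substitution should outrun β-hydride elimination, reduction and homocoupling. The closest known reaction type is the Li2CuCl4-catalysed coupling of primary alkyl Grignard reagents, α,ω-bis-Grignard reagents included, with primary alkyl bromides or sulfonates, long used to assemble lipid chains. No ring is closed and no stereocentre is created. The step needs chemoselective substitution at C(sp3)–Br and reaction at both magnesium termini: 8 has a single electrophilic site, an unbranched primary bromide four carbons from an arene that has no ring hydrogen left to metalate and carries only ethers and acetals inert to Grignard reagents, and keeping 8 in slight excess while 10 is added slowly should drive both ends to couple.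

Step 8
Reactants: 11 1,14-bis[2,6-bis(methoxymethoxy)-3,5-dimethoxy-4-methylphenyl]tetradecane
Product: 12 2,2'-(tetradecane-1,14-diyl)bis(4,6-dimethoxy-5-methylbenzene-1,3-diol)
Conditions: 3 M HCl in MeOH–THF, 45 °C, degassed
Reagents that add atoms: none
Why: Acid-catalysed transacetalisation to methanol cleaves the four aryl MOM acetals through oxocarbenium ions, while the aryl methyl ethers and the alkane chain are inert to dilute HCl.

Step 9
Reactants: 12 2,2'-(tetradecane-1,14-diyl)bis(4,6-dimethoxy-5-methylbenzene-1,3-diol)
Product: 13 3,3'-(tetradecane-1,14-diyl)bis(2-hydroxy-5-methoxy-6-methylcyclohexa-2,5-diene-1,4-dione)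
Conditions: PhI(OAc)2 (2.2 equiv), MeCN–THF–H2O, 0 °C
Reagents that add atoms: water, O
Why: Oxidative demethylation of a para-methoxyphenol, in which a phenol oxygen binds trivalent iodine, PhI departs, water adds at the para carbon and methanol is expelled to give the quinone; because each ring is mirror-symmetric about the axis through the chain-bearing and methyl-bearing carbons, oxidation across either hydroxy/methoxy pair (or via the ortho-quinone tautomer) should give the same quinone, with the surviving hydroxyl beside the chain and the surviving methoxyl beside the methyl.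

**Compound list**

1 | 2,6-dimethoxytoluene (1,3-dimethoxy-2-methylbenzene) | COc1cccc(OC)c1C | starting material
2 | 1,5-dibromo-2,4-dimethoxy-3-methylbenzene | COc1c(Br)cc(Br)c(OC)c1C | intermediate
3 | 2,2'-(4,6-dimethoxy-5-methyl-1,3-phenylene)bis(4,4,5,5-tetramethyl-1,3,2-dioxaborolane) | COc1c(B2OC(C)(C)C(C)(C)O2)cc(B2OC(C)(C)C(C)(C)O2)c(OC)c1C | intermediate
4 | 4,6-dimethoxy-5-methylbenzene-1,3-diol | COc1c(O)cc(O)c(OC)c1C | intermediate
5 | 1,5-bis(methoxymethoxy)-2,4-dimethoxy-3-methylbenzene | COCOc1cc(OCOC)c(OC)c(C)c1OC | intermediate
6 | 1,4-dibromobutane | BrCCCCBr | starting material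
7 | [2,6-bis(methoxymethoxy)-3,5-dimethoxy-4-methylphenyl]lithium | [Li]c1c(OCOC)c(OC)c(C)c(OC)c1OCOC | intermediate
8 | 2-(4-bromobutyl)-1,3-bis(methoxymethoxy)-4,6-dimethoxy-5-methylbenzene | COCOc1c(CCCCBr)c(OCOC)c(OC)c(C)c1OC | intermediate
9 | 1,6-dibromohexane | BrCCCCCCBr | starting material
10 | hexane-1,6-diylbis(magnesium bromide) | Br[Mg]CCCCCC[Mg]Br | intermediate
11 | 1,14-bis[2,6-bis(methoxymethoxy)-3,5-dimethoxy-4-methylphenyl]tetradecane | COCOc1c(CCCCCCCCCCCCCCc2c(OCOC)c(OC)c(C)c(OC)c2OCOC)c(OCOC)c(OC)c(C)c1OC | intermediate
12 | 2,2'-(tetradecane-1,14-diyl)bis(4,6-dimethoxy-5-methylbenzene-1,3-diol) | COc1c(C)c(OC)c(O)c(CCCCCCCCCCCCCCc2c(O)c(OC)c(C)c(OC)c2O)c1O | intermediate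
13 | 3,3'-(tetradecane-1,14-diyl)bis(2-hydroxy-5-methoxy-6-methylcyclohexa-2,5-diene-1,4-dione) | COC1=C(C)C(=O)C(O)=C(CCCCCCCCCCCCCCC2=C(O)C(=O)C(C)=C(OC)C2=O)C1=O | target

**Step count and risks**

Total steps: 9. Longest linear sequence: 8 steps (1 to 13 through steps 1–5, 7, 8 and 9); step 6 is a one-step side branch.

Steps most likely to fail:

Step 7. The two-fold coupling may stop after one terminus, the copper catalyst may homocouple Grignard termini, and magnesium–bromine exchange or Wurtz coupling carried over from step 6 may scramble chain lengths; each process would give tether homologues that are hard to separate from 11. Fallback, setting out from 8: the six-carbon unit is delivered as a boron reagent instead. Hexa-1,5-diene is hydroborated at both ends with 9-BBN-H in THF at room temperature to give 1,6-bis(9-borabicyclo[3.3.1]nonan-9-yl)hexane F1. This is coupled in the same flask with 8 (2.2 equiv) under Pd(OAc)2/PCy3/K3PO4·H2O in THF at room temperature, an alkyl–alkyl Suzuki–Miyaura coupling of primary bromides. The same C4'–C5' and C10'–C11' bonds form, and the route is rejoined at 11.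

Step 9. The free resorcinol rings are very electron-rich, so over-oxidation, oxidative coupling or aerial oxidation during handling of 12 may consume material before clean quinone formation. Fallback, setting out from 11: the rings are oxidised while the hydroxyls are still masked. (NH4)2Ce(NO3)6 in MeCN–H2O at 0 °C (oxidative dealkylation by tetravalent cerium across a para OMOM/OMe pair, either pair giving the same product) should give 3,3'-(tetradecane-1,14-diyl)bis[5-methoxy-2-(methoxymethoxy)-6-methylcyclohexa-2,5-diene-1,4-dione] F2. Brief treatment with dilute HCl in MeOH–THF at room temperature then removes the two vinylogous-ester MOM groups. The route is rejoined at 13 and 12 is bypassed.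

Step 5. The hindered aryllithium may substitute sluggishly, so that a second arylation of the product bromide and base-induced dehydrobromination of the dibromide compete. Fallback, setting out from 5 (lithiated to 7 as before): a monofunctional electrophile with a masked terminus is used. Alkylation with tert-butyl(4-iodobutoxy)dimethylsilane in THF should give tert-butyl{4-[2,6-bis(methoxymethoxy)-3,5-dimethoxy-4-methylphenyl]butoxy}dimethylsilane F3. Bu4NF in THF frees 4-[2,6-bis(methoxymethoxy)-3,5-dimethoxy-4-methylphenyl]butan-1-ol F4, and an Appel reaction (CBr4, PPh3, CH2Cl2, 0 °C) converts it into the bromide. The route is rejoined at 8.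

**Further compounds**

F1 | step 7 | 1,6-bis(9-borabicyclo[3.3.1]nonan-9-yl)hexane | C(CCCCCB1C2CCCC1CCC2)B1C2CCCC1CCC2
F2 | step 9 | 3,3'-(tetradecane-1,14-diyl)bis[5-methoxy-2-(methoxymethoxy)-6-methylcyclohexa-2,5-diene-1,4-dione] | COCOC1=C(CCCCCCCCCCCCCCC2=C(OCOC)C(=O)C(C)=C(OC)C2=O)C(=O)C(OC)=C(C)C1=O
F3 | step 5 | tert-butyl{4-[2,6-bis(methoxymethoxy)-3,5-dimethoxy-4-methylphenyl]butoxy}dimethylsilane | COCOc1c(CCCCO[Si](C)(C)C(C)(C)C)c(OCOC)c(OC)c(C)c1OC
F4 | step 5 | 4-[2,6-bis(methoxymethoxy)-3,5-dimethoxy-4-methylphenyl]butan-1-ol | COCOc1c(CCCCO)c(OCOC)c(OC)c(C)c1OC
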